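The readings were computed for substances that don't exist; scatter was added.

5.00 d is the span that matters here, the run-out time: the time by which the solid G of the green flask should be used up, reckoned below from the teal flask's last reading.

| flask | G | D | remark | time |
|---|---|---|---|---|
| green | 19 mM | 38 mM | the very flask that is asked about, followed so far |  |
| teal | 38 mM | 38 mM | run made earlier |  |
| flask | 19 mM | 38.0 mM |  | 10 d |

green run (percent of the G charged)

| time / h | L / % | Z / % |
|---|---|---|
| 4.00 | 0.5 | 4.1 |
| 8.00 | 0.8 | 7.1 |
| 15.0 | 2.6 | 9.0 |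
| 25.0 | 6.6 | 10.2 |
| 50.0 | 16.0 | 10.2 |

teal run (percent of the G charged)

| time / d | L / % | Z / % |
|---|---|---|
| 2.08 | 8.1 | 5.0 |
| 4.00 | 14.2 | 5.2 |
| 6.00 | 20.4 | 5.9 |
| 8.00 | 26.5 | 5.4 |
| 10.0 | 28.9 | 0 |

(each reading ± 0.3 percentage points)

1. L at 10 d, in percent of the G charged
2. concentration of Z in solution at 10 d, in percent of saturation

- G is a solid; its amount is given per volume of the solution
- at the start none of G is in solution
- Z means what is dissolved; the solid is not counted in it
- Z is what G becomes in solution

At 50.0 h the green flask reads [L] = 3.04 mM and [Z] = 1.94 mM. The teal flask, with twice the solid, reads 3.08 mM and 1.90 mM at 2.08 d, the same moment. So, within the scatter, the two flasks read alike in mM at that moment, and teal's larger solid charge shows in neither reading. Teal's Z falls from 5.4 % at 8.00 d to 0 % at 10.0 d, which reads as its solid gone within those days. Green's charge is half of teal's, which takes 0.301 of a power of ten off the time, so 10.0 d becomes 5.00 d. The asked 10 d lies 0.301 powers of ten later. The reckoning here therefore expects green to end, in percent of its own charge, near teal's 28.9 %, with Z at nil.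

The forecast gives 31.5 % (28 % to 37 %) and 0 % (0 % to 2 %), somewhat above the figure here for L: “Green's 19 mM should therefore run out at about 4.1 d.”

The green flask gives 30.0 % and 0 %.

    L ⇌ Q (K = 1.90, k = 1.40 × 10⁻⁵ s⁻¹)
    D + J → L (k = 8.40 × 10⁻⁴ M⁻¹ s⁻¹)
    Z → J (k = 2.20 × 10⁻⁵ s⁻¹)
    2 Z → X (k = 9.00 × 10⁻⁴ M⁻¹ s⁻¹)
    G ⇌ Z, rate k5*(cs5 - [Z]) while solid is left; crystals form when [Z] > cs5 (solubility = 7.90 mM, k = 8.90 × 10⁻⁶ s⁻¹)

G, the limiting reagent here, stands at 0 % at 5.00 d, with D at 57 % of its charge at the end. The flask holds a Q that the number does not show: 56.9 % of the G charged at 10 d. L and Q relax with a half-life of 0.375 d, short against 5.00 d. L goes from 32.5 % at 5.00 d to 30.0 % at 10 d, and J is down to 0.00519 %. Ten times the time, 100 d, leaves L at 30.0 %: the green flask is at rest.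

With 15 mM of D and the same G charge, the run-out time reckons again as 5.00 d, provided D leaves the dissolving alone, so G should be gone by 10 d. That flask gives G 0 %, with L at 25.7 % and J at 13.8 %.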